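**Retrosynthetic overview**

1. The strategy rests on ring B (C1–C10): the oxygen-bearing C2 and the C5=C6 alkene (C16 on C5) are separated only by the two methylene carbons C3 and C4, so with C2 as a ketone ring B is a cyclodec-4-enone. It is opened by a Claisen ring expansion to an eight-membered 2-methylene cyclic ether in which oxygen joins C2 to C6 and C6 carries the C5(=C4)C16 propenyl unit.
2. Ring C is closed last, by a Reformatsky reaction of a C7 2-bromopropanoate onto a C8 ketone. The enol ether comes from the eight-membered lactone (C2 acid, C6 alcohol) by methylenation.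
3. Chain C6–C9: C9/C8 by Eschenmoser–Claisen transfer from a C12 allylic alcohol and enolate hydroxylation; C7/C6 by a glycolate aldol; C5/C4/C16 by a 2-lithioallyl ether.
4. Ring A comes from (S)-carvone: C1 by two α'-substitutions, the C14 oxygen from the isopropenyl group, the 11,12-epoxide by iodolactonisation through the C8 carboxyl.
5. Ring order: A (carvone), then the epoxide, then the eight-membered ether, then B by ring expansion, then C.

Key step: step 25

**Remarks.** Atom labels: C1 quaternary fusion carbon (C15 its methyl), C2–C10 ring B, C11 (C20 its methyl) to C14 ring A, C16 the CH2 on C5, C17/C18/C19 the lactone CH, its methyl and its carbonyl. β is the face of ring A that bears C15, α the other face. The C6 carbinol centre (compounds 36–40) is destroyed in step 25; both epimers are carried and one is drawn. The CHBr centre of 49–51 is a mixture and is destroyed in step 33. 2-(Allyloxy)acetic acid 23 is taken as a purchasable compound.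

**Step 1**
Reactants: 1 (S)-carvone
Product: 3 (5S,6S)-6-(hydroxymethyl)carvone, via lithium dienolate 2 (not isolated)
Conditions: LiN(iPr)2, THF, −78 °C; CH2O (gas), −78 °C
Reagents that add atoms: formaldehyde, C=O
Why: Kinetic α'-deprotonation of the enone and aldol addition to monomeric formaldehyde attach the future C2 to the future C1; the new centre is enolised again in step 3.

**Step 2**
Reactants: 3 hydroxymethyl ketone
Product: 4 triethylsilyl ether of 3
Conditions: Et3SiCl, imidazole, CH2Cl2, 0 °C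
Reagents that add atoms: chlorotriethylsilane, CC[Si](Cl)(CC)CC
Why: Silylation of the primary alcohol blocks retro-aldol loss of formaldehyde and masks C2 until step 19.

**Step 3**
Reactants: 4 silyl ether
Product: 6 ketone with quaternary C1 (β-CH3, α-CH2OTES), via lithium enolate 5 (not isolated)
Conditions: LiN(iPr)2, THF/DMPU, −78 °C; MeI, −78 to −30 °C
Reagents that add atoms: iodomethane, CI
Why: Enolate alkylation should occur anti to the neighbouring isopropenyl group, so C15 ends trans and the CH2OTES arm cis to the future C14 oxygen.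

**Step 4**
Reactants: 6 enone
Product: 7 epoxy ketone (11β,12β-epoxide, C10 ketone)
Conditions: 30% H2O2, NaOH (cat.), MeOH, 0 °C
Reagents that add atoms: hydrogen peroxide, OO
Why: Weitz–Scheffer epoxidation; hydroperoxide should add to C12 anti to the C14 substituent, as with carvone itself, which puts the epoxide on the β face.

**Step 5**
Reactants: 7 epoxy ketone
Product: 9 C14 α-acetate, via methoxy hydroperoxide 8 (not isolated)
Conditions: O3, CH2Cl2/MeOH, −78 °C; then Ac2O, Et3N, DMAP, 0 °C to rt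
Reagents that add atoms: ozone, [O-][O+]=O; methanol, CO
Why: Ozonolysis of the only alkene followed by Criegee rearrangement, in which the ring carbon migrates to oxygen with retention, turns the isopropenyl group into the C14 acetate.

**Step 6**
Reactants: 9 acetate
Product: 10 C14 alcohol
Conditions: K2CO3 (cat.), MeOH, 0 °C
Reagents that add atoms: none
Why: Mild transesterification; low temperature and catalytic base are chosen to keep the β-hydroxy ketone from retro-aldol opening.

**Step 7**
Reactants: 10 alcohol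
Product: 11 C14 triethylsilyl ether
Conditions: Et3SiOTf, 2,6-lutidine, CH2Cl2, −78 °C
Reagents that add atoms: triethylsilyl trifluoromethanesulfonate, CC[Si](CC)(CC)OS(=O)(=O)C(F)(F)F
Why: Triflate silylation of the hindered secondary alcohol; the epoxide is deactivated towards the silyl triflate by the adjacent carbonyl.

**Step 8**
Reactants: 11 epoxy ketone
Product: 13 allylic alcohol (C12 β-OH, C10=C11), via epoxy hydrazone 12 (not isolated)
Conditions: N2H4·H2O, AcOH (cat.), MeOH, 0 °C to rt
Reagents that add atoms: none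
Why: Wharton transposition: the hydrazone opens the epoxide and loses nitrogen; the C12–O bond is untouched and stays β.

**Step 9**
Reactants: 13 allylic alcohol
Product: 15 amide (C10 β-CH2CONMe2 = C9, C8; C11=C12), via ketene N,O-acetal 14 (not isolated)
Conditions: MeC(OMe)2NMe2, xylene, 140 °C
Reagents that add atoms: N,N-dimethylacetamide dimethyl acetal, CN(C)C(C)(OC)OC
Why: Eschenmoser–Claisen rearrangement; the suprafacial [3,3] shift delivers C9 to C10 on the face of the C12 oxygen (β), sets C10 and moves the alkene to C11=C12.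

**Step 10**
Reactants: 15 amide
Product: 17 (9R)-α-hydroxy amide, via lithium amide enolate 16 (not isolated)
Conditions: LiN(iPr)2, THF, −78 °C; 2-(phenylsulfonyl)-3-phenyloxaziridine, −78 °C
Reagents that add atoms: 2-(phenylsulfonyl)-3-phenyloxaziridine, O=S(=O)(c1ccccc1)N1OC1c1ccccc1
Why: Davis enolate hydroxylation; with H10 eclipsing the (Z)-enolate (allylic strain) the oxidant should approach anti to the quaternary C1, which gives the 9R alcohol by 1,2-induction.

**Step 11**
Reactants: 17 hydroxy amide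
Product: 18 C9 4-methoxybenzyl ether
Conditions: NaH, 4-MeOC6H4CH2Cl, Bu4NI (cat.), DMF, 0 °C to rt
Reagents that add atoms: 4-methoxybenzyl chloride, COc1ccc(CCl)cc1
Why: Williamson etherification of the alkoxide of the α-hydroxy amide.

**Step 12**
Reactants: 18 γ,δ-unsaturated amide
Product: 20 iodolactone (C8(=O)–O–C11 on the β face, C12 α-iodide), via iminium lactone iodide 19 (not isolated)
Conditions: I2, NaHCO3, THF/H2O, 0 °C to rt, dark
Reagents that add atoms: iodine, II; water, O
Why: Iodolactonisation: the amide oxygen attacks the tertiary C11 5-exo and necessarily cis to C9, iodine adds anti at C12, and water hydrolyses the iminium ether.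

**Step 13**
Reactants: 20 iodolactone
Product: 21 epoxy methyl ester (11β,12β-epoxide, C8 CO2Me, C9 OPMB)
Conditions: K2CO3, MeOH, 0 °C to rt
Reagents that add atoms: methanol, CO
Why: Methanolysis of the lactone frees the C11 alkoxide, which displaces the anti-periplanar C12 iodide (iodolactone to epoxy ester conversion), so the epoxide is fixed cis to C9 and C15.

**Step 14**
Reactants: 21 methyl ester
Product: 22 C8 aldehyde
Conditions: iBu2AlH, CH2Cl2, −78 °C
Reagents that add atoms: none
Why: Partial ester reduction; the aluminium hemiacetal of the α-alkoxy ester is stable at low temperature and gives the aldehyde on work-up.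

**Step 15**
Reactants: 23 2-(allyloxy)acetic acid; 24 (R)-4-benzyloxazolidin-2-one
Product: 26 (R)-3-[2-(allyloxy)acetyl]-4-benzyloxazolidin-2-one, via pivalic mixed anhydride 25 (not isolated)
Conditions: tBuCOCl, Et3N, THF, −20 °C; then 24, LiCl, −20 °C to rt
Reagents that add atoms: none
Why: N-acylation of the oxazolidinone auxiliary through the mixed anhydride.

**Step 16**
Reactants: 22 aldehyde; 26 glycolyl imide
Product: 28 syn aldol adduct (C8 OH, C7 O-allyl, C6 acyl oxazolidinone), via boron enolate 27 (not isolated)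
Conditions: Bu2BOTf, Et3N, CH2Cl2, −78 to 0 °C; 22, −78 to −10 °C; pH 7 buffer, MeOH, H2O2, 0 °C
Reagents that add atoms: none
Why: Evans syn glycolate aldol; the (Z)-boron enolate reacts through a Zimmerman–Traxler chair under control of the (R)-benzyl auxiliary, which sets C7 as in the target, while C8 is oxidised later.

**Step 17**
Reactants: 28 aldol adduct
Product: 29 C8 tert-butyldimethylsilyl ether
Conditions: tBuMe2SiOTf, 2,6-lutidine, CH2Cl2, −78 °C
Reagents that add atoms: tert-butyldimethylsilyl trifluoromethanesulfonate, CC(C)(C)[Si](C)(C)OS(=O)(=O)C(F)(F)F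
Why: Triflate silylation of the hindered aldol hydroxyl at a temperature at which the trisubstituted epoxide should not be opened.

**Step 18**
Reactants: 29 imide
Product: 30 C6 primary alcohol
Conditions: LiBH4, MeOH (1 equiv), THF, 0 °C
Reagents that add atoms: none
Why: Reductive cleavage of the acyl oxazolidinone gives the primary alcohol and returns the auxiliary.

**Step 19**
Reactants: 30 alcohol
Product: 32 dialdehyde (C6 and C2), via bis-alkoxysulfonium salt 31 (not isolated)
Conditions: (COCl)2, DMSO, CH2Cl2, −78 to −35 °C; iPr2NEt, −78 to 0 °C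
Reagents that add atoms: none
Why: Swern oxidation; activated DMSO also cleaves the primary triethylsilyl ether, so both C6 and C2 become aldehydes while the two secondary silyl ethers should remain.

**Step 20**
Reactants: 33 2-bromoprop-2-en-1-ol
Product: 34 2-bromoallyl 4-methoxybenzyl ether
Conditions: NaH, 4-MeOC6H4CH2Cl, Bu4NI (cat.), THF, 0 °C to rt
Reagents that add atoms: 4-methoxybenzyl chloride, COc1ccc(CCl)cc1
Why: Williamson etherification of the allylic alcohol.

**Step 21**
Reactants: 32 dialdehyde; 34 bromide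
Product: 36 C6 allylic alcohol with free C2 aldehyde (C6 epimers), via 2-lithioallyl PMB ether 35 (not isolated)
Conditions: 34, t-BuLi (2 equiv), Et2O, −78 °C; then 32, THF, −78 °C
Reagents that add atoms: none
Why: Bromine–lithium exchange and 1,2-addition; the alkenyllithium should attack only the α-alkoxy C6 aldehyde, because the C2 aldehyde sits on the quaternary C1.

**Step 22**
Reactants: 36 hydroxy aldehyde
Product: 37 seco acid (C2 CO2H, C6 OH)
Conditions: NaClO2, NaH2PO4, 2-methyl-2-butene, t-BuOH/H2O, 0 °C to rt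
Reagents that add atoms: sodium chlorite, [Na+].[O-]Cl=O
Why: Pinnick oxidation converts the hindered aldehyde to the acid and leaves the allylic alcohol, alkenes and epoxide alone.

**Step 23**
Reactants: 37 seco acid
Product: 39 eight-membered lactone (O joins C2 and C6), via aroyl mixed anhydride 38 (not isolated)
Conditions: 2-methyl-6-nitrobenzoic anhydride, DMAP, CH2Cl2, high dilution, slow addition, rt
Reagents that add atoms: none
Why: Shiina macrolactonisation; ring A and the four substituted chain carbons limit the freedom of the seco acid and should bring the C6 hydroxyl close to the activated carboxyl.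

**Step 24**
Reactants: 39 lactone
Product: 40 2-methylene oxocane (C2=C3H2 enol ether)
Conditions: Cp2TiMe2, toluene, 75 °C, dark
Reagents that add atoms: dimethyltitanocene, C[Ti](C)(C1C=CC=C1)C1C=CC=C1
Why: Petasis methylenation of the lactone carbonyl; C1 has no hydrogen, so the exocyclic enol ether cannot isomerise into the ring.

**Step 25**
Reactants: 40 2-methylene oxocane
Product: 41 ring-expanded cyclodec-4-enone (C2 ketone, C5=C6 with C7 cis to C4)
Conditions: toluene, iPr2NEt (trace), 170 °C, sealed tube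
Reagents that add atoms: none
Why: On heating, the allyl vinyl ether C3=C2–O–C6–C5=C4 should undergo a concerted [3,3] sigmatropic (Claisen) shift in which the C3–C4 bond forms and the ring O–C6 bond breaks, with the gain of the C2 carbonyl as driving force. The closest known reaction type is the thermal ring enlargement of 2-methylene oxacycles that carry an alkenyl group on the other carbon attached to oxygen, which leads to cycloalk-4-enones. Ring B therefore arises by growth of the eight-membered ether by two atoms, not by joining the ends of a chain: the reacting termini C3 and C4 are exocyclic and C3, C4 and C5 are inserted between C2 and C6. No stereocentre is formed and C6 becomes trigonal, so both C6 epimers should converge on 41. The selectivity needed is the alkene geometry, C7 cis to C4 across C5=C6; the five-atom bridge C7–C8–C9–C10–C1 between C6 and C2 is too short to span the six-atom array and should hold C7 pseudo-axial in a chair-like array, the position that becomes cis to C4. The quaternary C1 keeps the enol ether exocyclic and ring A stiffens the ether ring.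

**Step 26**
Reactants: 41 ketone
Product: 42 C14 alcohol (β-hydroxy ketone)
Conditions: HF·pyridine, pyridine, THF, 0 °C
Reagents that add atoms: none
Why: Selective desilylation; the triethylsilyl ether is cleaved well before the hindered tert-butyldimethylsilyl ether at C8.

**Step 27**
Reactants: 42 β-hydroxy ketone
Product: 44 C2,C14 syn-diol (2R), via diethylborinate 43 (not isolated)
Conditions: Et2BOMe, THF/MeOH, −78 °C; NaBH4, −78 °C; MeOH work-up
Reagents that add atoms: none
Why: Narasaka–Prasad reduction; the boron chelate of O14 and the C2 carbonyl is a half-chair fused to ring A, and axial hydride attack anti to the axial C1–C10 bond should give the 1,3-syn diol.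

**Step 28**
Reactants: 44 diol
Product: 45 C2,C14 diacetate
Conditions: Ac2O, pyridine, DMAP (cat.), CH2Cl2, 0 °C to rt
Reagents that add atoms: acetic anhydride, CC(=O)OC(C)=O
Why: Acetylation of both secondary alcohols installs the two acetates of the target in one operation.

**Step 29**
Reactants: 45 allyl ether
Product: 47 C7 alcohol, via propenyl ether 46 (not isolated)
Conditions: [Ir(cod)(PMePh2)2]PF6 (cat., H2-activated), THF, rt; then I2, NaHCO3, THF/H2O, 0 °C
Reagents that add atoms: none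
Why: Iridium-catalysed isomerisation of the terminal allyl ether to the enol ether and its iodine-mediated hydrolysis free O7 under near-neutral conditions that spare the epoxide, acetates and both benzyl-type ethers.

**Step 30**
Reactants: 47 alcohol; 48 2-bromopropanoyl bromide
Product: 49 C7 2-bromopropanoate
Conditions: pyridine, CH2Cl2, −30 °C
Reagents that add atoms: none
Why: Acylation of the secondary allylic alcohol with the acid bromide.

**Step 31**
Reactants: 49 silyl ether
Product: 50 C8 alcohol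
Conditions: HF·pyridine, THF, 0 °C to rt
Reagents that add atoms: none
Why: Fluoride desilylation in acidic medium, which should not cause migration of the C7 acyl group or opening of the epoxide.

**Step 32**
Reactants: 50 alcohol
Product: 51 C8 ketone
Conditions: Dess–Martin periodinane, NaHCO3, CH2Cl2, 0 °C to rt
Reagents that add atoms: none
Why: Buffered Dess–Martin oxidation gives the α-acyloxy ketone without base that could epimerise C7 or C9.

**Step 33**
Reactants: 51 bromo ester ketone
Product: 53 ring C lactone (8R hydroxyl, 17R methyl), via samarium enolate 52 (not isolated)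
Conditions: SmI2, THF, −78 °C
Reagents that add atoms: none
Why: Samarium Reformatsky reaction; with the C8 carbonyl eclipsing C7–C6 and C9 anti to C6 in ring B, the enolate tethered through O7 should add on the O7 side to give the 8-hydroxyl cis to C6, and the epimerisable C17 is expected to carry its methyl trans to C9.

**Step 34**
Reactants: 53 bis(4-methoxybenzyl) ether
Product: 54 C9,C16-diol
Conditions: DDQ, CH2Cl2/pH 7 buffer, 0 °C
Reagents that add atoms: none
Why: Oxidative cleavage of both 4-methoxybenzyl ethers, conditions under which the epoxide, acetates and lactone are stable.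

**Step 35**
Reactants: 54 diol
Product: 56 target CNP0308390.1, via allylic mesylate 55 (not isolated)
Conditions: MsCl, 2,4,6-collidine, LiCl, DMF, 0 °C
Reagents that add atoms: lithium chloride, [Li+].[Cl-]
Why: Selective mesylation of the primary allylic alcohol and SN2 displacement by chloride; the hindered secondary C9 and tertiary C8 hydroxyls should not react.

**Compound list**

1 | (S)-carvone | CC(=C)[C@H]1CC=C(C)C(=O)C1 | starting material
2 | lithium dienolate of 1 (not isolated) | CC(=C)[C@H]1CC=C(C)C(O[Li])=C1 | intermediate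
3 | (5S,6S)-6-(hydroxymethyl)carvone | CC(=C)[C@H]1CC=C(C)C(=O)[C@@H]1CO | intermediate
4 | triethylsilyl ether of 3 | CC(=C)[C@H]1CC=C(C)C(=O)[C@@H]1CO[Si](CC)(CC)CC | intermediate
5 | lithium enolate of 4 (not isolated) | CC(=C)[C@H]1CC=C(C)C(O[Li])=C1CO[Si](CC)(CC)CC | intermediate
6 | enone with quaternary C1 (β-CH3, α-CH2OTES), C14 α-isopropenyl | CC(=C)[C@H]1CC=C(C)C(=O)[C@@]1(C)CO[Si](CC)(CC)CC | intermediate
7 | 11β,12β-epoxy C10 ketone | CC(=C)[C@H]1C[C@@H]2O[C@]2(C)C(=O)[C@@]1(C)CO[Si](CC)(CC)CC | intermediate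
8 | methoxy hydroperoxide from 7 (not isolated; peroxy carbon unassigned) | CC(OC)(OO)[C@H]1C[C@@H]2O[C@]2(C)C(=O)[C@@]1(C)CO[Si](CC)(CC)CC | intermediate
9 | C14 α-acetate epoxy ketone | CC(=O)O[C@H]1C[C@@H]2O[C@]2(C)C(=O)[C@@]1(C)CO[Si](CC)(CC)CC | intermediate
10 | C14 α-alcohol epoxy ketone | O[C@H]1C[C@@H]2O[C@]2(C)C(=O)[C@@]1(C)CO[Si](CC)(CC)CC | intermediate
11 | C14 triethylsilyl ether epoxy ketone | CC[Si](CC)(CC)O[C@H]1C[C@@H]2O[C@]2(C)C(=O)[C@@]1(C)CO[Si](CC)(CC)CC | intermediate
12 | hydrazone of 11 (not isolated) | CC[Si](CC)(CC)O[C@H]1C[C@@H]2O[C@]2(C)C(=NN)[C@@]1(C)CO[Si](CC)(CC)CC | intermediate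
13 | allylic alcohol, C12 β-OH, C10=C11 | CC[Si](CC)(CC)O[C@H]1C[C@H](O)C(C)=C[C@@]1(C)CO[Si](CC)(CC)CC | intermediate
14 | ketene N,O-acetal of 13 (not isolated) | CC[Si](CC)(CC)O[C@H]1C[C@H](OC(=C)N(C)C)C(C)=C[C@@]1(C)CO[Si](CC)(CC)CC | intermediate
15 | N,N-dimethylamide, C9 on the β face of C10, C11=C12 | CC[Si](CC)(CC)O[C@H]1CC=C(C)[C@H](CC(=O)N(C)C)[C@@]1(C)CO[Si](CC)(CC)CC | intermediate
16 | lithium (Z)-enolate of 15 (not isolated) | CC[Si](CC)(CC)O[C@H]1CC=C(C)[C@H](/C=C(\O[Li])N(C)C)[C@@]1(C)CO[Si](CC)(CC)CC | intermediate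
17 | (9R)-α-hydroxy amide | CC[Si](CC)(CC)O[C@H]1CC=C(C)[C@H]([C@@H](O)C(=O)N(C)C)[C@@]1(C)CO[Si](CC)(CC)CC | intermediate
18 | C9 4-methoxybenzyl ether amide | CC[Si](CC)(CC)O[C@H]1CC=C(C)[C@H]([C@@H](OCc2ccc(OC)cc2)C(=O)N(C)C)[C@@]1(C)CO[Si](CC)(CC)CC | intermediate
19 | iminium lactone iodide (not isolated) | CC[Si](CC)(CC)O[C@H]1C[C@@H](I)[C@]2(C)OC(=[N+](C)C)[C@H](OCc3ccc(OC)cc3)[C@@H]2[C@@]1(C)CO[Si](CC)(CC)CC.[I-] | intermediate
20 | iodolactone, O on C11 β, iodide on C12 α | CC[Si](CC)(CC)O[C@H]1C[C@@H](I)[C@]2(C)OC(=O)[C@H](OCc3ccc(OC)cc3)[C@@H]2[C@@]1(C)CO[Si](CC)(CC)CC | intermediate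
21 | 11β,12β-epoxy methyl ester | CC[Si](CC)(CC)O[C@H]1C[C@@H]2O[C@]2(C)[C@H]([C@@H](OCc3ccc(OC)cc3)C(=O)OC)[C@@]1(C)CO[Si](CC)(CC)CC | intermediate
22 | C8 aldehyde | CC[Si](CC)(CC)O[C@H]1C[C@@H]2O[C@]2(C)[C@H]([C@@H](OCc3ccc(OC)cc3)C=O)[C@@]1(C)CO[Si](CC)(CC)CC | intermediate
23 | 2-(allyloxy)acetic acid | C=CCOCC(=O)O | starting material
24 | (R)-4-benzyloxazolidin-2-one | O=C1N[C@H](Cc2ccccc2)CO1 | starting material
25 | pivalic mixed anhydride of 23 (not isolated) | C=CCOCC(=O)OC(=O)C(C)(C)C | intermediate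
26 | (R)-3-[2-(allyloxy)acetyl]-4-benzyloxazolidin-2-one | C=CCOCC(=O)N1[C@H](Cc2ccccc2)COC1=O | intermediate
27 | (Z)-dibutylboron enolate of 26 (not isolated) | C=CCO/C=C(\OB(CCCC)CCCC)N1[C@H](Cc2ccccc2)COC1=O | intermediate
28 | syn aldol adduct, C8 OH, C7 O-allyl | CC[Si](CC)(CC)O[C@H]1C[C@@H]2O[C@]2(C)[C@H]([C@@H](OCc3ccc(OC)cc3)[C@H](O)[C@@H](OCC=C)C(=O)N3[C@H](Cc4ccccc4)COC3=O)[C@@]1(C)CO[Si](CC)(CC)CC | intermediate
29 | C8 tert-butyldimethylsilyl ether of 28 | CC[Si](CC)(CC)O[C@H]1C[C@@H]2O[C@]2(C)[C@H]([C@@H](OCc3ccc(OC)cc3)[C@H](O[Si](C)(C)C(C)(C)C)[C@@H](OCC=C)C(=O)N3[C@H](Cc4ccccc4)COC3=O)[C@@]1(C)CO[Si](CC)(CC)CC | intermediate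
30 | C6 primary alcohol | CC[Si](CC)(CC)O[C@H]1C[C@@H]2O[C@]2(C)[C@H]([C@@H](OCc3ccc(OC)cc3)[C@H](O[Si](C)(C)C(C)(C)C)[C@@H](OCC=C)CO)[C@@]1(C)CO[Si](CC)(CC)CC | intermediate
31 | bis(alkoxysulfonium) chloride at O6 and O2 (not isolated) | CC[Si](CC)(CC)O[C@H]1C[C@@H]2O[C@]2(C)[C@H]([C@@H](OCc3ccc(OC)cc3)[C@H](O[Si](C)(C)C(C)(C)C)[C@@H](OCC=C)CO[S+](C)C)[C@@]1(C)CO[S+](C)C.[Cl-].[Cl-] | intermediate
32 | C6,C2 dialdehyde | CC[Si](CC)(CC)O[C@H]1C[C@@H]2O[C@]2(C)[C@H]([C@@H](OCc3ccc(OC)cc3)[C@H](O[Si](C)(C)C(C)(C)C)[C@@H](OCC=C)C=O)[C@@]1(C)C=O | intermediate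
33 | 2-bromoprop-2-en-1-ol | C=C(Br)CO | starting material
34 | 2-bromoallyl 4-methoxybenzyl ether | C=C(Br)COCc1ccc(OC)cc1 | intermediate
35 | 2-lithioallyl 4-methoxybenzyl ether (not isolated) | C=C([Li])COCc1ccc(OC)cc1 | intermediate
36 | C6 allylic alcohol with C2 aldehyde (C6 epimers, one drawn) | CC[Si](CC)(CC)O[C@H]1C[C@@H]2O[C@]2(C)[C@H]([C@@H](OCc3ccc(OC)cc3)[C@H](O[Si](C)(C)C(C)(C)C)[C@@H](OCC=C)[C@@H](O)C(=C)COCc3ccc(OC)cc3)[C@@]1(C)C=O | intermediate
37 | seco acid (C6 epimers, one drawn) | CC[Si](CC)(CC)O[C@H]1C[C@@H]2O[C@]2(C)[C@H]([C@@H](OCc3ccc(OC)cc3)[C@H](O[Si](C)(C)C(C)(C)C)[C@@H](OCC=C)[C@@H](O)C(=C)COCc3ccc(OC)cc3)[C@@]1(C)C(=O)O | intermediate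
38 | mixed anhydride of 37 with 2-methyl-6-nitrobenzoic acid (not isolated) | CC[Si](CC)(CC)O[C@H]1C[C@@H]2O[C@]2(C)[C@H]([C@@H](OCc3ccc(OC)cc3)[C@H](O[Si](C)(C)C(C)(C)C)[C@@H](OCC=C)[C@@H](O)C(=C)COCc3ccc(OC)cc3)[C@@]1(C)C(=O)OC(=O)c3c(C)cccc3[N+](=O)[O-] | intermediate
39 | eight-membered lactone, O joins C2 and C6 (C6 epimers, one drawn) | CC[Si](CC)(CC)O[C@H]1C[C@@H]2O[C@]2(C)[C@@H]3[C@@H](OCc4ccc(OC)cc4)[C@H](O[Si](C)(C)C(C)(C)C)[C@@H](OCC=C)[C@H](C(=C)COCc5ccc(OC)cc5)OC(=O)[C@@]13C | intermediate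
40 | 2-methylene oxocane, key-step precursor (C6 epimers, one drawn) | CC[Si](CC)(CC)O[C@H]1C[C@@H]2O[C@]2(C)[C@@H]3[C@@H](OCc4ccc(OC)cc4)[C@H](O[Si](C)(C)C(C)(C)C)[C@@H](OCC=C)[C@H](C(=C)COCc5ccc(OC)cc5)OC(=C)[C@@]13C | intermediate
41 | cyclodec-4-enone, key-step product | CC[Si](CC)(CC)O[C@H]1C[C@@H]2O[C@]2(C)[C@@H]3[C@@H](OCc4ccc(OC)cc4)[C@H](O[Si](C)(C)C(C)(C)C)[C@@H](OCC=C)/C=C(/COCc5ccc(OC)cc5)CCC(=O)[C@@]13C | intermediate
42 | C14 alcohol, C2 ketone | O[C@H]1C[C@@H]2O[C@]2(C)[C@@H]3[C@@H](OCc4ccc(OC)cc4)[C@H](O[Si](C)(C)C(C)(C)C)[C@@H](OCC=C)/C=C(/COCc5ccc(OC)cc5)CCC(=O)[C@@]13C | intermediate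
43 | C14 diethylborinate of 42 (not isolated) | CCB(CC)O[C@H]1C[C@@H]2O[C@]2(C)[C@@H]3[C@@H](OCc4ccc(OC)cc4)[C@H](O[Si](C)(C)C(C)(C)C)[C@@H](OCC=C)/C=C(/COCc5ccc(OC)cc5)CCC(=O)[C@@]13C | intermediate
44 | C2,C14 syn-diol | O[C@H]1C[C@@H]2O[C@]2(C)[C@@H]3[C@@H](OCc4ccc(OC)cc4)[C@H](O[Si](C)(C)C(C)(C)C)[C@@H](OCC=C)/C=C(/COCc5ccc(OC)cc5)CC[C@@H](O)[C@@]13C | intermediate
45 | C2,C14 diacetate | CC(=O)O[C@H]1C[C@@H]2O[C@]2(C)[C@@H]3[C@@H](OCc4ccc(OC)cc4)[C@H](O[Si](C)(C)C(C)(C)C)[C@@H](OCC=C)/C=C(/COCc5ccc(OC)cc5)CC[C@@H](OC(C)=O)[C@@]13C | intermediate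
46 | C7 prop-1-enyl ether (not isolated; E/Z mixture) | CC(=O)O[C@H]1C[C@@H]2O[C@]2(C)[C@@H]3[C@@H](OCc4ccc(OC)cc4)[C@H](O[Si](C)(C)C(C)(C)C)[C@@H](OC=CC)/C=C(/COCc5ccc(OC)cc5)CC[C@@H](OC(C)=O)[C@@]13C | intermediate
47 | C7 alcohol | CC(=O)O[C@H]1C[C@@H]2O[C@]2(C)[C@@H]3[C@@H](OCc4ccc(OC)cc4)[C@H](O[Si](C)(C)C(C)(C)C)[C@@H](O)/C=C(/COCc5ccc(OC)cc5)CC[C@@H](OC(C)=O)[C@@]13C | intermediate
48 | 2-bromopropanoyl bromide | CC(Br)C(Br)=O | starting material
49 | C7 2-bromopropanoate (CHBr epimers) | CC(=O)O[C@H]1C[C@@H]2O[C@]2(C)[C@@H]3[C@@H](OCc4ccc(OC)cc4)[C@H](O[Si](C)(C)C(C)(C)C)[C@@H](OC(=O)C(C)Br)/C=C(/COCc5ccc(OC)cc5)CC[C@@H](OC(C)=O)[C@@]13C | intermediate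
50 | C8 alcohol | CC(=O)O[C@H]1C[C@@H]2O[C@]2(C)[C@@H]3[C@@H](OCc4ccc(OC)cc4)[C@H](O)[C@@H](OC(=O)C(C)Br)/C=C(/COCc5ccc(OC)cc5)CC[C@@H](OC(C)=O)[C@@]13C | intermediate
51 | C8 ketone | CC(=O)O[C@H]1C[C@@H]2O[C@]2(C)[C@@H]3[C@@H](OCc4ccc(OC)cc4)C(=O)[C@@H](OC(=O)C(C)Br)/C=C(/COCc5ccc(OC)cc5)CC[C@@H](OC(C)=O)[C@@]13C | intermediate
52 | samarium ester enolate (not isolated) | CC(=O)O[C@H]1C[C@@H]2O[C@]2(C)[C@@H]3[C@@H](OCc4ccc(OC)cc4)C(=O)[C@@H](OC(O[Sm](I)I)=CC)/C=C(/COCc5ccc(OC)cc5)CC[C@@H](OC(C)=O)[C@@]13C | intermediate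
53 | ring C lactone with PMB ethers at O9 and O16 | CC(=O)O[C@H]1C[C@@H]2O[C@]2(C)[C@@H]3[C@@H](OCc4ccc(OC)cc4)[C@@]5(O)[C@H](/C=C(/COCc6ccc(OC)cc6)CC[C@@H](OC(C)=O)[C@@]13C)OC(=O)[C@@H]5C | intermediate
54 | C9,C16-diol | CC(=O)O[C@H]1C[C@@H]2O[C@]2(C)[C@@H]3[C@@H](O)[C@@]4(O)[C@H](/C=C(/CO)CC[C@@H](OC(C)=O)[C@@]13C)OC(=O)[C@@H]4C | intermediate
55 | C16 mesylate (not isolated) | CC(=O)O[C@H]1C[C@@H]2O[C@]2(C)[C@@H]3[C@@H](O)[C@@]4(O)[C@H](/C=C(/COS(C)(=O)=O)CC[C@@H](OC(C)=O)[C@@]13C)OC(=O)[C@@H]4C | intermediate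
56 | CNP0308390.1 | CC(=O)O[C@H]1C[C@@H]2O[C@]2(C)[C@@H]2[C@@H](O)[C@@]3(O)[C@H](/C=C(/CCl)CC[C@@H](OC(C)=O)[C@@]12C)OC(=O)[C@@H]3C | target

**Step count.** 35 steps in total. The longest linear sequence is 33 steps (steps 1–14, 16–19 and 21–35 from (S)-carvone).

**Steps most likely to fail**

Step 25 (ring expansion). The thermal shift may be slow for one C6 epimer, and the acid-sensitive enol ether may hydrolyse or fragment before it rearranges. The fallback leaves the thermal pericyclic mode and sets out from 40: with iBu3Al in CH2Cl2 at −78 to 0 °C the C6–O bond is ionised by the Lewis acid, the ring enlarges at low temperature and the aluminium reagent reduces the new carbonyl in the same flask. This should give the ring-expanded C2 alcohol F1, which Dess–Martin oxidation returns to the route at 41.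

Step 8 (Wharton transposition). Condensation of hydrazine with a carbonyl flanked by two fully substituted carbons may be so slow that epoxide opening or desilylation takes over. The fallback sets out from 11: NaBH4 in MeOH gives the epoxy alcohol F2, then NaH, CS2 and MeI give the xanthate F3. Bu3SnH with AIBN in toluene at 80 °C generates the C10 radical, which opens the epoxide by β-scission, and hydrogen transfer to the C12 oxygen radical returns the route at 13.

Step 23 (lactonisation). Acyl transfer at the neopentyl carboxyl may be slow, so that intermolecular esterification or aroylation of the C6 hydroxyl by the reagent competes with closure of the eight-membered ring. The fallback sets out from 37 and activates the alcohol instead of the acid: Mitsunobu lactonisation (PPh3, DIAD, toluene, high dilution) closes the ring by carboxylate attack at C6 with inversion. This is harmless because both C6 epimers serve, and the route is rejoined at 39; no new compound arises (F0).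

**Further compounds**

F1 | step 25 | ring-expanded C2 alcohol (C2 epimers) | CC[Si](CC)(CC)O[C@H]1C[C@@H]2O[C@]2(C)[C@@H]3[C@@H](OCc4ccc(OC)cc4)[C@H](O[Si](C)(C)C(C)(C)C)[C@@H](OCC=C)/C=C(/COCc5ccc(OC)cc5)CCC(O)[C@@]13C
F2 | step 8 | C10 epoxy alcohol (C10 epimers) | CC[Si](CC)(CC)O[C@H]1C[C@@H]2O[C@]2(C)C(O)[C@@]1(C)CO[Si](CC)(CC)CC
F3 | step 8 | C10 S-methyl xanthate | CC[Si](CC)(CC)O[C@H]1C[C@@H]2O[C@]2(C)C(OC(=S)SC)[C@@]1(C)CO[Si](CC)(CC)CC
F0 | step 23 | none | none
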